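3 questions stand here, one choice and two yields, and I answer them with one level.

the same everywhere: G 12 µM

| charge | E | Z | temperature | remark | time |
|---|---|---|---|---|---|
| maple | 0.067 M | 0.0024 mol% | 18 °C | run made earlier |  |
| birch | 0.15 M | 0.0024 mol% | 32 °C | run made earlier |  |
| ash | 0.10 M | 0.0048 mol% | 18 °C | run made earlier |  |
| south-west | 0.10 M | 0.0024 mol% | 12 °C |  | 20 min |
| south-east | 0.10 M | 0.0024 mol% | 37 °C |  | 20 min |

| run | time / min | D / % | E / % |
|---|---|---|---|
| maple | 3.00 | 8.4 | 88.3 |
| maple | 6.00 | 13.5 | 80.3 |
| maple | 10.0 | 16.9 | 69.0 |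
| maple | 12.0 | 18.1 | 64.3 |
| birch | 1.00 | 7.3 | 88.2 |
| birch | 2.00 | 11.3 | 75.5 |
| birch | 4.00 | 13.5 | 55.9 |
| ash | 1.00 | 8.1 | 91.9 |
| ash | 2.00 | 14.3 | 82.6 |
| ash | 5.00 | 27.1 | 60.4 |
| ash | 12.0 | 36.1 | 29.9 |

(scatter of a reading: 0.5 percentage points)

* the flask with the highest amount of D, in percent of the E charged ("all alike" if they lie within 1.5 percentage points) (south-west / south-east / all alike)
* final D, as a percentage of the E charged, in south-west
* final D, as a percentage of the E charged, in south-east

Take what is neither E nor D, the gap, and suppose each wasting event removes one E and one D. Its growth, divided by the product of E and D and by the E charged, is a waste constant. Between late readings I get 2.26 /M/min in ash and 2.52 /M/min in maple: different charges, nearly one value, so I trust it. Birch gives 7.21 /M/min. Stepping along the temperature, south-west gets 1.49 /M/min and south-east 10.7 /M/min.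

D is made with a pseudo-first-order making constant: half of E lost plus D found, per minute and per E present. Ash offers two ways to it, 0.0868 /min from early readings and 0.0625 /min from late ones, and they part. Birch parts too, 0.102 /min against 0.0830 /min. The early figure is the cheat: the constant sinks as a run goes on, so Z seems to fade, by 0.0438 /min in ash and 0.103 /min in birch. Scaled to the Z charged, south-west starts at 0.0358 /min and fades by 0.0303 /min; south-east starts at 0.0798 /min and fades by 0.140 /min.

Set making against wasting and E cancels. Twice the making constant over the waste constant and the E charged is 0.901 % for south-east at 20 min: the ceiling of D, the level at which D is made as fast as it is wasted. With its mean making constant 0.0277 /min, south-west has a ceiling of 37.1 %, and D climbs toward it over an E-weighted time. Taking E from making alone, that time is 15.8 min and D 25.6 %. Putting this answer back, since each wasted D takes an E too, the time shrinks to 13.9 min and D to 23.9 %. South-east's D trails its sinking ceiling from above, so I commit to south-west.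

The forecast, higher than mine for south-west, says south-west, with 31 % there and 1.5 % in south-east: “D is not a clean product”. The flasks give south-west, with 21.8 % there and 3.28 % in south-east.

    D ⇌ J (K = 23.5, k = 0.00173 /s, Ea = 91.0 kJ/mol, ΔH = −31.0 kJ/mol)
    E + Z → D + Z, rate k2*[E]*[Z]/(1 + ([E]/Km2) + ([D]/Kp2)) (0.0678 M, 0.133 M, k = 2070 /M/s, Ea = 39.0 kJ/mol)
    Z + G ⇌ L (K = 3.24 × 10⁶ /M, k = 248 /M/s, Ea = 38.0 kJ/mol, ΔH = −8.00 kJ/mol)
    Z → X (k = 1.96 × 10⁻⁵ /s, Ea = 286 kJ/mol)
    E + D → Q (k = 0.0827 /M/s, Ea = 64.0 kJ/mol)
    (constants at 37 °C)

Take the turning of E + D into Q out of south-east and D ends at 15.3 % instead of 3.28 %, the largest single effect on that run. South-east's D stands above its ceiling of 0.901 %, made at 0.499 of the rate at which it is used. South-west ends with D at 21.8 %, below its ceiling of 37.1 % and up from 17.7 % at 10.0 min.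

Readings and results were computed with made-up constants; the scatter is artificial.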